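**Retrosynthetic overview**
- The target, 2,3,5-tribromo-6-(1,1-dibromopropyl)-4H-pyran-4-one, is cut at the exocyclic bond C6–C1'. This gives 2,3,5-tribromo-4H-pyran-4-one (C6–H) and a (1,1-dibromopropyl)boronic ester. Both halves are first hung on one boron atom, then a 1,2-metalate rearrangement turns C–B–C into C–C, and bromine removes the boron.
- Enabling feature: C6 of the pyranone ring lies between ring oxygen O1 and brominated C5, so it carries the only acidic C–H. C1' is linked through C6=C5–C4=O to the ring carbonyl, so a boron on C1' acts as a vinylogous boron enolate. Of the two geminal bromines at C1', one is the carbenoid bromine that stays and the other replaces boron.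
- The tribromopyranone comes from 4H-pyran-4-one by electrophilic dibromination at C3/C5, then zincation and bromination at C2.
- The boron reagent comes from 1,1-dibromopropane by carbenoid borylation.
- Ring order: the single ring (the 4-pyranone) is bought intact, and no ring is formed in the route.

Key step: step 4

Remark on the chemistry: the target has no stereocentre (C1' carries two bromines and the ring is planar). It is therefore achiral, the SMILES defines it completely, and no enantioselective step is needed. Transient stereocentres on the way are racemic.

**Step 1**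
Reactants: 1 4H-pyran-4-one
Product: 2 3,5-dibromo-4H-pyran-4-one
Conditions: Br2 (2.2 equiv), NaOAc (2.2 equiv), AcOH, 60 °C
Reagents that add atoms: bromine, BrBr
Why: Electrophilic bromination (addition–elimination) goes to C3 and C5, the β-carbons of the two ring enol ether units and the only nucleophilic positions of a 4-pyranone, while acetate takes up HBr so that the ring is not shut down as its hydroxypyrylium salt; no stereocentre is formed.

**Step 2**
Reactants: 2 3,5-dibromo-4H-pyran-4-one
Product: 4 2,3,5-tribromo-4H-pyran-4-one, via pyranonylzinc chloride 3 (not isolated)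
Conditions: TMPZnCl·LiCl (1.05 equiv), THF, 0 °C; then Br2 (1.1 equiv), −40 → 0 °C
Reagents that add atoms: bromine, BrBr; TMPZnCl·LiCl, CC1(C)CCCC(C)(C)N1[Zn]Cl.[Li+].[Cl-] (its ZnCl stands only in 3)
Why: Deprotonative zincation with a hindered TMP–zinc amide followed by a bromine quench, a reaction type known for chromones and related 4-pyranone rings, takes one of the two equivalent C2/C6–H bonds (acidified by O1 and the neighbouring C–Br), the covalent C–Zn bond resists loss of the adjacent bromide, and one equivalent of base keeps it to one site; no stereocentre is formed.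

**Step 3**
Reactants: 5 1,1-dibromopropane; 6 2-isopropoxy-4,4,5,5-tetramethyl-1,3,2-dioxaborolane
Product: 9 2-(1,1-dibromopropyl)-4,4,5,5-tetramethyl-1,3,2-dioxaborolane, via 1,1-dibromopropyllithium 7 (not isolated), via lithium isopropoxyborate 8 (not isolated)
Conditions: LDA (1.05 equiv) added to 5 + 6, THF/Et2O, −100 °C; then HCl·Et2O (2.1 equiv), −100 °C → rt
Reagents that add atoms: lithium diisopropylamide, [Li]N(C(C)C)C(C)C (its Li stands only in 7 and 8)
Why: Carbenoid borylation as used to make the (dihaloalkyl)boronic esters of the Matteson homologation: LDA deprotonates the 1,1-dibromoalkane, the borate ester already in the flask traps carbenoid 7 faster than it loses LiBr, and acid at low temperature strips isopropoxide from 8 before anything migrates; no stereocentre is formed.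

**Step 4**
Reactants: 4 2,3,5-tribromo-4H-pyran-4-one; 9 2-(1,1-dibromopropyl)-4,4,5,5-tetramethyl-1,3,2-dioxaborolane
Product: 13 2,3,5-tribromo-6-(1,1-dibromopropyl)-4H-pyran-4-one (target), via pyranonylmagnesium chloride 10 (not isolated), via boron ate complex 11 (not isolated), via alpha-bromo boronic ester 12 (not isolated)
Conditions: TMPMgCl·LiCl (1.05 equiv), THF, −78 °C; 9 (1.2 equiv), −78 → 0 °C; Br2 (1.5 equiv), CH2Cl2, −78 → 0 °C; cyclohexene quench
Reagents that add atoms: bromine, BrBr; TMPMgCl·LiCl, CC1(C)CCCC(C)(C)N1[Mg]Cl.[Li+].[Cl-] (its MgCl stands only in 10 and 11)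
Why: Proposed new method: TMPMgCl·LiCl removes the only ring hydrogen of 4 (C6–H, acidified by O1 and C5–Br), Grignard 10 adds to the empty p orbital of the boron of 9, and in ate complex 11 the ring carbon C6 migrates from boron to the neighbouring CBr2 carbon while one bromide leaves anti to it with help from Mg2+ (1,2-metalate rearrangement), which makes the C6–C1' bond and gives 12. The closest known reaction type is the Matteson homologation in its variant of a Grignard reagent plus a (1,1-dihaloalkyl)boronic ester; new are the 4-pyranon-2-yl migrating group and the closing stage, in which the C1'–B bond of 12, a vinylogous boron enolate through C6=C5–C4=O, is loosened by the halide ions in the flask and cleaved by Br2 at C1' (closest known types: bromination of boron enolates and halodeboronation of boronate complexes), so that the boron tether leaves exactly where the second bromine is needed. No ring is closed. The one new stereocentre, C1' of 12, forms as a racemate and vanishes when it becomes the CBr2 carbon, so nothing has to be controlled. The step needs attack of 10 at boron and not at bromine of 9, one migration only and no second homologation: the α-bromines make boron strongly Lewis acidic, the pinacol oxygens are poor migrating groups, 9 is used in slight excess so that neutral, more hindered 12 meets no free 10, and even a bromine-philic exchange would give tetrabromopyranone plus the boron-stabilised bromo carbanion, which can recombine by addition–elimination at the vinylogous acyl bromide carbon to the same 12. The ring C–Br bonds should survive because no alkyllithium, low-valent metal or nucleophilic base is present and the flask stays at or below 0 °C.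

**Compound list**
1 | 4H-pyran-4-one | O=c1ccocc1 | starting material
2 | 3,5-dibromo-4H-pyran-4-one | O=c1c(Br)cocc1Br | intermediate
3 | (3,5-dibromo-4-oxo-4H-pyran-2-yl)zinc chloride | O=c1c(Br)coc([Zn]Cl)c1Br | intermediate
4 | 2,3,5-tribromo-4H-pyran-4-one | O=c1c(Br)coc(Br)c1Br | intermediate
5 | 1,1-dibromopropane | CCC(Br)Br | starting material
6 | 2-isopropoxy-4,4,5,5-tetramethyl-1,3,2-dioxaborolane | CC(C)OB1OC(C)(C)C(C)(C)O1 | starting material
7 | 1,1-dibromopropyllithium | CCC([Li])(Br)Br | intermediate
8 | lithium (1,1-dibromopropyl)(isopropoxy)(pinacolato)borate | CCC(Br)(Br)[B-]1(OC(C)C)OC(C)(C)C(C)(C)O1.[Li+] | intermediate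
9 | 2-(1,1-dibromopropyl)-4,4,5,5-tetramethyl-1,3,2-dioxaborolane | CCC(Br)(Br)B1OC(C)(C)C(C)(C)O1 | intermediate
10 | (3,5,6-tribromo-4-oxo-4H-pyran-2-yl)magnesium chloride | O=c1c(Br)c(Br)oc([Mg]Cl)c1Br | intermediate
11 | chloromagnesium (1,1-dibromopropyl)(pinacolato)(3,5,6-tribromo-4-oxo-4H-pyran-2-yl)borate | CCC(Br)(Br)[B-]1(OC(C)(C)C(C)(C)O1)c2oc(Br)c(Br)c(=O)c2Br.[Mg+]Cl | intermediate
12 | 2,3,5-tribromo-6-[1-bromo-1-(4,4,5,5-tetramethyl-1,3,2-dioxaborolan-2-yl)propyl]-4H-pyran-4-one (racemic) | CCC(Br)(B1OC(C)(C)C(C)(C)O1)c2oc(Br)c(Br)c(=O)c2Br | intermediate
13 | 2,3,5-tribromo-6-(1,1-dibromopropyl)-4H-pyran-4-one (achiral) | CCC(Br)(Br)c1oc(Br)c(Br)c(=O)c1Br | target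

**Step count**
Total step count: 4. Longest linear sequence: 3 (steps 1, 2, 4). Step 3 is a one-step side branch.

**Steps most likely to fail**

1. **Step 4 (Proposed new method).**
   - What may go wrong: complexation of the electron-poor, ortho-substituted Grignard with the hindered boron may be slow or reversible, so that self-condensation of 10 at the C–Br next to O1 of another ring takes over.
   - The tertiary bromide 12 may lose HBr.
   - The C–B bond may undergo protonolysis before bromine arrives.
   - Fallback (known chemistry only), setting out from 4 and coming back at 13: 4 is magnesiated as before to 10 and added to propanal at −78 °C (1,2-addition, which makes the same ring–chain bond). This gives the chloromagnesium alkoxide of the carbinol F1 and, after a water quench, racemic 2,3,5-tribromo-6-(1-hydroxypropyl)-4H-pyran-4-one F2. PBr3 in CH2Cl2 at 0 °C should turn it into racemic 2,3,5-tribromo-6-(1-bromopropyl)-4H-pyran-4-one F3. A Wohl–Ziegler bromination (NBS, AIBN or light, PhCF3, reflux) at the remaining C1'–H, the only activated C–H left, should then give 13.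

2. **Step 3.**
   - What may go wrong: the lithium carbenoid may lose LiBr by α-elimination before the borate traps it, or isopropoxide may migrate from boron to carbon while 8 warms before acidification.
   - Fallback without any carbenoid, setting out from 6 and coming back at 9: n-PrMgCl in THF at −78 °C → rt replaces the isopropoxy group of 6 and gives 4,4,5,5-tetramethyl-2-propyl-1,3,2-dioxaborolane F4. Radical bromination α to boron (NBS, light, PhCF3), which relies on the stabilised α-boryl radical, should give racemic 2-(1-bromopropyl)-4,4,5,5-tetramethyl-1,3,2-dioxaborolane F5. A second equivalent under the same conditions should give 9.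

3. **Step 2.**
   - What may go wrong: single and double metalation of the two equivalent C–H bonds may be poorly discriminated (metal–hydrogen scrambling between 3 and 2), so that several bromination levels form side by side.
   - Fallback that removes the selectivity question, setting out from 2 and coming back at 10: an excess of TMPZnCl·LiCl (2.3 equiv) zincates both positions to (3,5-dibromo-4-oxo-4H-pyran-2,6-diyl)bis(zinc chloride) F6, and an excess of Br2 gives the symmetric 2,3,5,6-tetrabromo-4H-pyran-4-one F7. One equivalent of iPrMgCl·LiCl in THF at −78 °C then performs a single bromine–magnesium exchange at one of the two equivalent positions next to O1, the site preferred in 2,3-dibrominated oxygen heterocycles. This delivers 10 directly for step 4.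

**Further compounds**
F1 | step 4 | chloromagnesium 1-(3,5,6-tribromo-4-oxo-4H-pyran-2-yl)propan-1-olate (racemic) | CCC(O[Mg]Cl)c1oc(Br)c(Br)c(=O)c1Br
F2 | step 4 | 2,3,5-tribromo-6-(1-hydroxypropyl)-4H-pyran-4-one (racemic) | CCC(O)c1oc(Br)c(Br)c(=O)c1Br
F3 | step 4 | 2,3,5-tribromo-6-(1-bromopropyl)-4H-pyran-4-one (racemic) | CCC(Br)c1oc(Br)c(Br)c(=O)c1Br
F4 | step 3 | 4,4,5,5-tetramethyl-2-propyl-1,3,2-dioxaborolane | CCCB1OC(C)(C)C(C)(C)O1
F5 | step 3 | 2-(1-bromopropyl)-4,4,5,5-tetramethyl-1,3,2-dioxaborolane (racemic) | CCC(Br)B1OC(C)(C)C(C)(C)O1
F6 | step 2 | (3,5-dibromo-4-oxo-4H-pyran-2,6-diyl)bis(zinc chloride) | O=c1c(Br)c([Zn]Cl)oc([Zn]Cl)c1Br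
F7 | step 2 | 2,3,5,6-tetrabromo-4H-pyran-4-one | O=c1c(Br)c(Br)oc(Br)c1Br
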